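The isoflavan is cut through C3–C4 and O1–C2. Ring A carries O1 on C8a ortho to the C4 methylene on C4a, a latent o-quinone methide O1=C8a–C4a=C4, and C3 is the α-carbon of the ring-B arylacetic acid. Because C4 is unsubstituted, C3 is the only stereocentre. One isothiourea-catalysed [4+2] of the chiral ammonium enolate with the methide forms both bonds, the pyranone ring and (3S). The precursors are 2,3,4-trimethoxy-6-(tosylmethyl)phenol and the dibenzyl-protected hydroquinone acetic acid, the latter pre-activated as its pivalic mixed anhydride before the free phenol is added. Reduction, Mitsunobu closure, debenzylation and oxidation finish.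

Key step: step 7

Assumption: atoms are numbered as in the chroman (O1, C2, C3, C4, C4a, C5–C8, C8a). The target is read as 3S (C2 > ring-B carbon > C4 > H), and the same spatial arrangement is named 3S in 12, 14, 15 and 16 and 2S in 13. The catalyst enantiomer is chosen from the accepted shielding model of N-acylated isothioureas; the commercially available mirror-image catalyst would be used should the first run show the opposite sense.

Step 1
Reactants: 1 2,3,4-trimethoxyphenol
Product: 2 6-(hydroxymethyl)-2,3,4-trimethoxyphenol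
Conditions: HCHO (37% aq., 3 equiv), NaOH (1.1 equiv), H2O, rt, N2; then AcOH to pH 6, 0 °C
Reagents that add atoms: formaldehyde (C=O)
Why: Lederer–Manasse hydroxymethylation, in which the phenoxide attacks formaldehyde through the only free carbon ortho to the oxygen (the para carbon and the other ortho carbon carry OMe), so a single salicyl alcohol should form, and at room temperature its onward condensation should be slow.

Step 2
Reactants: 2 6-(hydroxymethyl)-2,3,4-trimethoxyphenol
Product: 3 2,3,4-trimethoxy-6-(tosylmethyl)phenol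
Conditions: TolSO2Na (3 equiv), HCO2H/H2O, rt
Reagents that add atoms: sodium p-toluenesulfinate (Cc1ccc(cc1)S(=O)[O-].[Na+])
Why: Acid-promoted SN1 substitution of the benzylic hydroxyl, in which protonation and loss of water give the ortho-hydroxybenzyl cation and the soft sulfinate, present in excess, captures it through sulfur to give the sulfone as the thermodynamic product.

Step 3
Reactants: 4 2,3-dimethoxy-1,4-benzoquinone
Product: 6 1,4-bis(benzyloxy)-2,3-dimethoxybenzene, via 2,3-dimethoxybenzene-1,4-diol 5 (not isolated)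
Conditions: Na2S2O4, EtOAc/H2O, rt; crude hydroquinone then BnBr, K2CO3, DMF, 60 °C, N2
Reagents that add atoms: benzyl bromide (BrCc1ccccc1)
Why: Dithionite reduction of the quinone followed by Williamson etherification of both phenols (reductive alkylation), with the air-sensitive hydroquinone carried on crude under nitrogen.

Step 4
Reactants: 6 1,4-bis(benzyloxy)-2,3-dimethoxybenzene
Product: 7 1,4-bis(benzyloxy)-5-bromo-2,3-dimethoxybenzene
Conditions: NBS (1.0 equiv), MeCN, 0 °C to rt, dark
Reagents that add atoms: N-bromosuccinimide (O=C1CCC(=O)N1Br)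
Why: Electrophilic aromatic bromination of a tetra-oxygenated arene whose two free positions are equivalent by symmetry, so one equivalent of NBS should give a single monobromide.

Step 5
Reactants: 7 1,4-bis(benzyloxy)-5-bromo-2,3-dimethoxybenzene
Product: 8 ethyl 2-[2,5-bis(benzyloxy)-3,4-dimethoxyphenyl]acetate
Conditions: BrZnCH2CO2Et (1.5 equiv), Pd2(dba)3 (2.5 mol%), XPhos (10 mol%), THF, 60 °C
Reagents that add atoms: (2-ethoxy-2-oxoethyl)zinc bromide (CCOC(=O)C[Zn]Br)
Why: Negishi-type palladium-catalysed arylation of a Reformatsky zinc enolate (oxidative addition of the electron-rich aryl bromide, transmetalation, reductive elimination), run without strong base so the benzyl ethers are untouched.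

Step 6
Reactants: 8 ethyl 2-[2,5-bis(benzyloxy)-3,4-dimethoxyphenyl]acetate
Product: 9 2-[2,5-bis(benzyloxy)-3,4-dimethoxyphenyl]acetic acid
Conditions: LiOH·H2O, THF/MeOH/H2O, rt; then 1 M HCl
Reagents that add atoms: lithium hydroxide ([Li+].[OH-])
Why: Saponification of the ethyl ester and acidification, conditions to which aryl benzyl and methyl ethers are inert.

Step 7
Reactants: 3 2,3,4-trimethoxy-6-(tosylmethyl)phenol; 9 2-[2,5-bis(benzyloxy)-3,4-dimethoxyphenyl]acetic acid
Product: 12 (3S)-3-[2,5-bis(benzyloxy)-3,4-dimethoxyphenyl]-6,7,8-trimethoxychroman-2-one, via 2-[2,5-bis(benzyloxy)-3,4-dimethoxyphenyl]acetic pivalic anhydride 10 (not isolated), via 2,3,4-trimethoxy-6-methylidenecyclohexa-2,4-dien-1-one 11 (not isolated)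
Conditions: 9 (1.3 equiv), PivCl, iPr2NEt, CH2Cl2, 0 °C, 20 min; then (2R,3S)-HyperBTM (10 mol%), Cs2CO3, 3 (1.0 equiv, slow addition), CH2Cl2, 0 °C to rt; cold filtration through silica
Reagents that add atoms: none
Why: The pre-formed mixed anhydride 10 N-acylates the isothiourea and pivalate removes the α-proton (acidified by the α-aryl group) to give the (Z)-ammonium enolate, held coplanar with the catalyst by the 1,5-O···S contact, while Cs2CO3 deprotonates 3 and toluenesulfinate is expelled (E1cB) to give o-quinone methide 11; the enolate α-carbon (C3) adds to the methide carbon C4 and the resulting phenoxide O1 attacks the acylammonium carbonyl C2, releasing the catalyst. The closest known reaction type is the isothiourea- or NHC-catalysed Michael addition–lactonisation of arylacetic-acid-derived enolates with o-quinone methides generated in situ from 2-(sulfonylalkyl)phenols, which gives 3-aryl-3,4-dihydrocoumarins. The pyranone ring closes in two events, intermolecular C3–C4 conjugate addition followed by 6-exo-trig O-acylation (O1–C2). C3 is controlled by the catalyst alone: the pseudo-axial C2-phenyl group of (2R,3S)-HyperBTM shields one enolate face, and addition to the open Si face of the α-carbon is predicted to give 3S. The step needs enantiofacial selectivity and cross-reaction ahead of methide self-condensation and phenol acylation; these are secured by the unsubstituted C4 (no second stereocentre, no diastereomers), by forming the anhydride before the phenol is introduced, and by slow release of the electron-rich trimethoxy methide from a heterogeneous base into an excess of enolate precursor. The base is filtered off cold so that the acidic C3–H of the aryl lactone is not exchanged.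

Step 8
Reactants: 12 (3S)-3-[2,5-bis(benzyloxy)-3,4-dimethoxyphenyl]-6,7,8-trimethoxychroman-2-one
Product: 13 (2S)-2-[2,5-bis(benzyloxy)-3,4-dimethoxyphenyl]-3-(2-hydroxy-3,4,5-trimethoxyphenyl)propan-1-ol
Conditions: LiAlH4, THF, −20 to 0 °C; Rochelle salt work-up
Reagents that add atoms: none
Why: Hydride reduction of the aryl lactone to phenol and primary alcohol, which at low temperature should be faster than enolisation, so the α-aryl stereocentre is carried through unchanged.

Step 9
Reactants: 13 (2S)-2-[2,5-bis(benzyloxy)-3,4-dimethoxyphenyl]-3-(2-hydroxy-3,4,5-trimethoxyphenyl)propan-1-ol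
Product: 14 (3S)-3-[2,5-bis(benzyloxy)-3,4-dimethoxyphenyl]-6,7,8-trimethoxy-3,4-dihydro-2H-chromene
Conditions: PPh3, DIAD, THF, 0 °C to rt
Reagents that add atoms: none
Why: Intramolecular Mitsunobu etherification, in which the primary alcohol is activated as its alkoxyphosphonium and displaced by the phenol (6-exo-tet) to re-form O1–C2, while C3 is not a reacting centre and keeps its configuration.

Step 10
Reactants: 14 (3S)-3-[2,5-bis(benzyloxy)-3,4-dimethoxyphenyl]-6,7,8-trimethoxy-3,4-dihydro-2H-chromene
Product: 16 abruquinone B, 2,3-dimethoxy-5-[(3S)-6,7,8-trimethoxy-3,4-dihydro-2H-chromen-3-yl]cyclohexa-2,5-diene-1,4-dione, via 2,3-dimethoxy-5-[(3S)-6,7,8-trimethoxy-3,4-dihydro-2H-chromen-3-yl]benzene-1,4-diol 15 (not isolated)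
Conditions: H2 (1 atm), 10% Pd/C, EtOAc, rt; filter under N2; then Ag2O, MgSO4, EtOAc/Et2O, rt
Reagents that add atoms: none
Why: Hydrogenolysis of the two aryl benzyl ethers gives the electron-rich hydroquinone, which neutral silver(I) oxide oxidises to the p-quinone, whereas the fully etherified ring A cannot be oxidised under these conditions and C3 is not touched.

Compound list
1 | 2,3,4-trimethoxyphenol | COc1ccc(O)c(OC)c1OC | starting material
2 | 6-(hydroxymethyl)-2,3,4-trimethoxyphenol | OCc1cc(OC)c(OC)c(OC)c1O | intermediate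
3 | 2,3,4-trimethoxy-6-(tosylmethyl)phenol | Cc1ccc(cc1)S(=O)(=O)Cc1cc(OC)c(OC)c(OC)c1O | intermediate
4 | 2,3-dimethoxy-1,4-benzoquinone | COC1=C(OC)C(=O)C=CC1=O | starting material
5 | 2,3-dimethoxybenzene-1,4-diol | COc1c(O)ccc(O)c1OC | intermediate
6 | 1,4-bis(benzyloxy)-2,3-dimethoxybenzene | COc1c(OCc2ccccc2)ccc(OCc2ccccc2)c1OC | intermediate
7 | 1,4-bis(benzyloxy)-5-bromo-2,3-dimethoxybenzene | COc1c(OCc2ccccc2)cc(Br)c(OCc2ccccc2)c1OC | intermediate
8 | ethyl 2-[2,5-bis(benzyloxy)-3,4-dimethoxyphenyl]acetate | CCOC(=O)Cc1cc(OCc2ccccc2)c(OC)c(OC)c1OCc1ccccc1 | intermediate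
9 | 2-[2,5-bis(benzyloxy)-3,4-dimethoxyphenyl]acetic acid | OC(=O)Cc1cc(OCc2ccccc2)c(OC)c(OC)c1OCc1ccccc1 | intermediate
10 | 2-[2,5-bis(benzyloxy)-3,4-dimethoxyphenyl]acetic pivalic anhydride | CC(C)(C)C(=O)OC(=O)Cc1cc(OCc2ccccc2)c(OC)c(OC)c1OCc1ccccc1 | intermediate
11 | 2,3,4-trimethoxy-6-methylidenecyclohexa-2,4-dien-1-one (o-quinone methide) | C=C1C=C(OC)C(OC)=C(OC)C1=O | intermediate
12 | (3S)-3-[2,5-bis(benzyloxy)-3,4-dimethoxyphenyl]-6,7,8-trimethoxychroman-2-one | O=C1Oc2c(OC)c(OC)c(OC)cc2C[C@H]1c1cc(OCc2ccccc2)c(OC)c(OC)c1OCc1ccccc1 | intermediate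
13 | (2S)-2-[2,5-bis(benzyloxy)-3,4-dimethoxyphenyl]-3-(2-hydroxy-3,4,5-trimethoxyphenyl)propan-1-ol | OC[C@@H](Cc1cc(OC)c(OC)c(OC)c1O)c1cc(OCc2ccccc2)c(OC)c(OC)c1OCc1ccccc1 | intermediate
14 | (3S)-3-[2,5-bis(benzyloxy)-3,4-dimethoxyphenyl]-6,7,8-trimethoxy-3,4-dihydro-2H-chromene | COc1c(OC)c(OCc2ccccc2)cc([C@H]2COc3c(cc(OC)c(OC)c3OC)C2)c1OCc1ccccc1 | intermediate
15 | 2,3-dimethoxy-5-[(3S)-6,7,8-trimethoxy-3,4-dihydro-2H-chromen-3-yl]benzene-1,4-diol | COc1c(OC)c(O)cc([C@H]2COc3c(cc(OC)c(OC)c3OC)C2)c1O | intermediate
16 | abruquinone B, 2,3-dimethoxy-5-[(3S)-6,7,8-trimethoxy-3,4-dihydro-2H-chromen-3-yl]cyclohexa-2,5-diene-1,4-dione | COC1=C(OC)C(=O)C([C@H]2COc3c(cc(OC)c(OC)c3OC)C2)=CC1=O | target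

Total step count: 10. Longest linear sequence: 8 steps (4 to 16, steps 3–10).

Steps most likely to fail

Step 7. The unsubstituted methide may oligomerise faster than the hindered ortho-benzyloxy enolate captures it, or the catalyst-bound enolate may discriminate its faces poorly. The fallback sets out from 1 and 9 and comes back at 14, so that steps 8 and 9 are skipped. Ortho-formylation of 1 (MgCl2, Et3N, paraformaldehyde, MeCN, reflux) should give 2-hydroxy-3,4,5-trimethoxybenzaldehyde F1. Perkin–Oglialoro condensation of this aldehyde with 9 (Ac2O, Et3N, 110 °C) should give 3-[2,5-bis(benzyloxy)-3,4-dimethoxyphenyl]-6,7,8-trimethoxy-2H-chromen-2-one F2. DIBAL-H reduction of the unsaturated lactone should give (2Z)-2-[2,5-bis(benzyloxy)-3,4-dimethoxyphenyl]-3-(2-hydroxy-3,4,5-trimethoxyphenyl)prop-2-en-1-ol F3, and Mitsunobu closure (PPh3, DIAD) should give 3-[2,5-bis(benzyloxy)-3,4-dimethoxyphenyl]-6,7,8-trimethoxy-2H-chromene F4. Iridium-catalysed asymmetric hydrogenation of the trisubstituted chromene double bond (chiral Ir–phosphine–oxazoline catalyst, H2, CH2Cl2), with the ligand enantiomer chosen for 3S, should then give 14 with the benzyl ethers intact.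

Step 8. The basic aluminate may enolise the α-aryl aryl ester before hydride delivery is complete, eroding the configuration at C3. The fallback sets out from 12 and comes back at 14, so that 13 and step 9 are skipped. DIBAL-H in CH2Cl2 at −78 °C, a Lewis-acidic and non-basic hydride, should stop at (3S)-3-[2,5-bis(benzyloxy)-3,4-dimethoxyphenyl]-6,7,8-trimethoxy-3,4-dihydro-2H-chromen-2-ol F5 (both C2 epimers). Ionic hydrogenation with Et3SiH and BF3·OEt2 at −78 to −40 °C should remove the anomeric hydroxyl through the cyclic oxocarbenium ion and give the chroman 14 directly.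

Step 1. Under aqueous base the salicyl alcohol may lose water and be captured by unreacted phenoxide, so that diarylmethane condensation competes with clean mono-hydroxymethylation. The fallback sets out from 1 and comes back at 2. Heating 1 with phenylboronic acid and paraformaldehyde in toluene with catalytic propionic acid under azeotropic removal of water (boron-templated, ortho-specific hydroxymethylation) should give 6,7,8-trimethoxy-2-phenyl-4H-1,3,2-benzodioxaborinine F6, in which the new benzylic oxygen is held as the cyclic boronate and cannot condense. Exchange of the boronate with propane-1,3-diol at room temperature should then free 2 without exposure to aqueous base.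

Further compounds
F1 | step 7 | 2-hydroxy-3,4,5-trimethoxybenzaldehyde | O=Cc1cc(OC)c(OC)c(OC)c1O
F2 | step 7 | 3-[2,5-bis(benzyloxy)-3,4-dimethoxyphenyl]-6,7,8-trimethoxy-2H-chromen-2-one | O=C1Oc2c(OC)c(OC)c(OC)cc2C=C1c1cc(OCc2ccccc2)c(OC)c(OC)c1OCc1ccccc1
F3 | step 7 | (2Z)-2-[2,5-bis(benzyloxy)-3,4-dimethoxyphenyl]-3-(2-hydroxy-3,4,5-trimethoxyphenyl)prop-2-en-1-ol | OC/C(=C\c1cc(OC)c(OC)c(OC)c1O)c1cc(OCc2ccccc2)c(OC)c(OC)c1OCc1ccccc1
F4 | step 7 | 3-[2,5-bis(benzyloxy)-3,4-dimethoxyphenyl]-6,7,8-trimethoxy-2H-chromene | COc1cc2C=C(COc2c(OC)c1OC)c1cc(OCc2ccccc2)c(OC)c(OC)c1OCc1ccccc1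
F5 | step 8 | (3S)-3-[2,5-bis(benzyloxy)-3,4-dimethoxyphenyl]-6,7,8-trimethoxy-3,4-dihydro-2H-chromen-2-ol (both C2 epimers) | OC1Oc2c(OC)c(OC)c(OC)cc2C[C@H]1c1cc(OCc2ccccc2)c(OC)c(OC)c1OCc1ccccc1
F6 | step 1 | 6,7,8-trimethoxy-2-phenyl-4H-1,3,2-benzodioxaborinine | COc1cc2COB(c3ccccc3)Oc2c(OC)c1OC
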